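- At late times the question turns round: for the most X to come before 4.0 d in the asked flask, [X] must stop rising inside that time.

| setting | blue | green | teal | flask |
|---|---|---|---|---|
| L | 0.067 M | 0.15 M | 0.10 M | 0.10 M |
| Q | 0.01 mol% | 0.01 mol% | 0.015 mol% | 0.01 mol% |
| remark | run made earlier | run made earlier | run made earlier |  |
| time |  |  |  | 4.0 d |

| run | time / d | X / % |
|---|---|---|
| blue | 1.04 | 12.8 |
| blue | 1.67 | 26.3 |
| blue | 2.00 | 31.4 |
| blue | 3.00 | 50.1 |
| green | 1.04 | 9.4 |
| green | 1.67 | 18.2 |
| green | 2.00 | 17.2 |
| green | 3.00 | 26.9 |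
| teal | 1.04 | 12.2 |
| teal | 1.67 | 22.8 |
| teal | 2.00 | 26.9 |
| teal | 3.00 | 43.1 |

(each reading ± 1 percentage point)
- the moment within 4.0 d at which there is most X
- the amount of X, in percent of the L charged, at that time
- the first time at which X reaches 34%, in the same percent, in d

- Between 2.00 d and 3.00 d, blue gains 0.0125 M d⁻¹ and green 0.0146 M d⁻¹, at the loading of the asked flask and at charges on either side of its 0.10 M.
- I take their mean, 0.0135 M d⁻¹, and call it the late gain: the [X] made per day after the start-up, an apparent zero order in L.
- At that gain, [X] in the asked flask would need 7.39 d to equal the charge of L, longer than 4.0 d. Green's rise of 9.7 percentage points from 2.00 d to 3.00 d is also larger than the scatter of 1 point, so this last step of green shows no fall.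
- My own reckoning starts from the mean [X] of blue and green at 3.00 d. One more late gain gives 50.5% at 4.0 d, and stepping back gives 34% at 2.78 d.
- The forecast, with figures slightly apart from mine, says 51% at 4 d and 2.75 d for 34%, “with no sign of a decline”.
- The asked flask gives 49.2% at 4.00 d, and reaches 34% at 2.74 d.

    L ⇌ E, rate k1*(cs1 - [E]) while solid is left; crystals form when [E] > cs1 (solubility = 34.0 mM, k = 0.0297 h⁻¹)
    X + Q ⇌ D + Q, rate k2*[Q]*[X] forward; the back reaction follows from the equilibrium constant (K = 0.482, k = 775 L mol⁻¹ h⁻¹)
    Q + X ⇌ G (K = 8.98 L mol⁻¹, k = 0.595 L mol⁻¹ h⁻¹)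
    E + Q → X + Q, rate k4*[E]*[Q]/(1 + ([E]/Km4)) (0.255 M, k = 8140 L mol⁻¹ h⁻¹)

- At 1.87 d, free X in the asked flask is made 5.81 times faster than it is used up, each step taken net and its going into other forms counted as use. From 2.00 d to 4.00 d the asked flask gains 0.0124 M d⁻¹; the late gain read from blue and green was 0.0135 M d⁻¹. A neighbour flask, the same but with 0.017 mol% of Q, ends at 55.0%, and its excess over the asked flask equals 0.434 d of late gain.

The runs are calculated for an exercise; the scatter is artificial.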